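Ring B of the chromene is disconnected into a four-carbon vinylketene unit (C6, C7, C8, C8a) and a two-carbon ynol ether unit (C4a, C5). Heating 2-alkynyl-3-isopropoxycyclobutenone 5 with prenylated methoxyalkyne 11 should assemble the pentasubstituted benzene in one Danheiser benzannulation, forming C4a–C8a, C5–C6 and C8–C8a. The step exploits the 1,3,5-trioxygenated pattern of ring B: it delivers the C8a oxygen as a free phenol next to the prenyl chain on C4a, the C5 oxygen as its methyl ether and the C7 oxygen as an isopropyl ether, all three distinguished. Chromene closure, alkyne dioxygenation and isopropyl removal then finish the target.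

Key step: step 5

Remark: the target is achiral, so no stereocentre has to be set. Cyclobutane-1,3-dione is assumed to be purchasable and is handled as its enol. The connectivity of cyclobutenone 5 and phenol 16 was checked atom by atom against the cascade and needs no correction. Isopropyl is kept as the C7 mask because it survives every step up to the diketone and can then be removed next to two methyl ethers.

Step 1
Reactants: 1 cyclobutane-1,3-dione
Product: 2 3-isopropoxycyclobut-2-en-1-one
Conditions: i-PrOH (1.2 equiv), PPh3, DIAD, THF, 0 °C → rt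
Reagents that add atoms: propan-2-ol, CC(C)O
Why: Mitsunobu O-alkylation, in which the strongly acidic enol of the dione protonates the PPh3–DIAD betaine and its oxygen then displaces Ph3PO from the isopropoxyphosphonium ion, should give the vinylogous ester under neutral, cold conditions that do not expose the strained dione to ring-cleaving acid or base.

Step 2
Reactants: 2 3-isopropoxycyclobut-2-en-1-one
Product: 3 2-iodo-3-isopropoxycyclobut-2-en-1-one
Conditions: NIS (1.05 equiv), MeCN, 0 °C → rt, dark
Reagents that add atoms: N-iodosuccinimide, O=C1CCC(=O)N1I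
Why: C2 is the nucleophilic enol-ether carbon of the vinylogous ester, so electrophilic α-iodination followed by loss of the C2 proton should give the 2-iodoenone, as in the α-halogenation of 3-alkoxyenones.

Step 3
Reactants: 3 2-iodo-3-isopropoxycyclobut-2-en-1-one; 4 4-ethynylanisole (1-ethynyl-4-methoxybenzene)
Product: 5 3-isopropoxy-2-[(4-methoxyphenyl)ethynyl]cyclobut-2-en-1-one
Conditions: PdCl2(PPh3)2 (3 mol%), CuI (5 mol%), i-Pr2NEt (2 equiv), THF, 0 °C → rt
Reagents that add atoms: none
Why: Sonogashira coupling of an α-iodoenone, which adds oxidatively to zerovalent palladium at or below room temperature; the hindered tertiary amine is chosen because it cannot substitute at C3 or open the four-membered ring as a secondary amine could.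

Step 4
Reactants: 6 2-chloro-1,1-dimethoxyethane; 7 1-bromo-3-methylbut-2-ene
Product: 11 1-methoxy-5-methylhex-4-en-1-yne, via 1-chloro-2-methoxyethene 8 (not isolated), via methoxyethyne 9 (not isolated), via sodium methoxyacetylide 10 (not isolated)
Conditions: NaNH2 (3.0 equiv), NH3(l), −33 °C; then 7 (1.0 equiv), −40 → −33 °C; pentane extraction, distillation at reduced pressure
Reagents that add atoms: none
Why: Double elimination from the chloroacetal (loss of methanol, then of HCl) and deprotonation give the sodium alkoxyacetylide, which is alkylated by SN2 attack at the primary carbon of prenyl bromide (the established acetal route to 1-alkoxyalkynes); exactly three equivalents of amide are used so that no free base is left to isomerise the skipped enyne.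

Step 5
Reactants: 5 3-isopropoxy-2-[(4-methoxyphenyl)ethynyl]cyclobut-2-en-1-one; 11 1-methoxy-5-methylhex-4-en-1-yne
Product: 16 5-isopropoxy-3-methoxy-4-[(4-methoxyphenyl)ethynyl]-2-(3-methylbut-2-enyl)phenol, via vinylketene 12 (not isolated), via 4-vinylcyclobutenone 13 (not isolated), via dienylketene 14 (not isolated), via cyclohexadienone 15 (not isolated)
Conditions: 11 (1.5 equiv), toluene (0.5 M), 120 °C, sealed tube; then KOH, MeOH, rt (cleaves any aryl ester by-product)
Reagents that add atoms: none
Why: Danheiser benzannulation: thermal 4π opening of cyclobutenone 5 (C1–C4 cleavage) gives vinylketene 12, whose ketene C=C adds [2+2] to ynol ether 11 to give 4-vinylcyclobutenone 13, a second 4π opening gives dienylketene 14, and 6π electrocyclisation followed by tautomerisation of cyclohexadienone 15 gives phenol 16. The closest known reaction type is the benzannulation of cyclobutenones with alkoxyalkynes, and thermal opening of 3-alkoxycyclobutenones is familiar from squarate-derived systems, although the vinylogous ester character of 5 calls for a higher temperature than 3-alkylcyclobutenones need. Ring B closes by a disrotatory 6π electrocyclisation that joins the ketene carbon (C8a) to the methylene terminus (C8), after C4a–C8a and C5–C6 have been made in the [2+2] step. No stereocentre remains in 16, since the quaternary centre of racemic 13 is lost on ring opening. The regiochemistry of the [2+2] step is required and is fixed by polarity: the nucleophilic β-carbon of the ynol ether, which carries the prenyl group, bonds to the electrophilic ketene carbon, so prenyl ends next to the new hydroxyl and methoxy next to the alkynyl carbon. The step also needs 14 to close onto its vinyl terminus and not onto the alkyne, which reversible opening of 13 and the much lower barrier of the pericyclic closure compared with a diradical enyne–ketene cyclisation should secure, while the methyl ynol ether, having no β-hydrogen for retro-ene loss of an alkene, tolerates the temperature.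

Step 6
Reactants: 16 5-isopropoxy-3-methoxy-4-[(4-methoxyphenyl)ethynyl]-2-(3-methylbut-2-enyl)phenol
Product: 18 7-isopropoxy-5-methoxy-6-[(4-methoxyphenyl)ethynyl]-2,2-dimethyl-2H-chromene, via o-quinone methide 17 (not isolated)
Conditions: DDQ (1.1 equiv), benzene, 80 °C
Reagents that add atoms: none
Why: DDQ removes hydride from the benzylic carbon of the electron-rich o-prenylphenol to give o-quinone methide 17, which closes by oxa-6π electrocyclisation to the 2,2-dimethyl-2H-chromene, the standard dehydrogenative cyclisation of o-prenylphenols.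

Step 7
Reactants: 18 7-isopropoxy-5-methoxy-6-[(4-methoxyphenyl)ethynyl]-2,2-dimethyl-2H-chromene
Product: 19 1-(7-isopropoxy-5-methoxy-2,2-dimethyl-2H-chromen-6-yl)-2-(4-methoxyphenyl)ethane-1,2-dione
Conditions: Ph3PAuNTf2 (5 mol%), 2,3-dichloropyridine N-oxide (3 equiv), PhCl, 80 °C
Reagents that add atoms: 2,3-dichloropyridine N-oxide, [O-][n+]1cccc(Cl)c1Cl
Why: Gold-catalysed double oxidation of a diarylalkyne, in which the N-oxide adds to the gold-activated alkyne, N–O cleavage gives an α-oxo gold carbene and a second N-oxide oxidises it to the 1,2-diketone; both alkyne carbons become carbonyls, so the site of first attack is irrelevant, and the neutral conditions should spare the chromene alkene and the isopropyl ether.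

Step 8
Reactants: 19 1-(7-isopropoxy-5-methoxy-2,2-dimethyl-2H-chromen-6-yl)-2-(4-methoxyphenyl)ethane-1,2-dione
Product: 21 1-(7-hydroxy-5-methoxy-2,2-dimethyl-2H-chromen-6-yl)-2-(4-methoxyphenyl)ethane-1,2-dione, via aryloxydichloroborane 20 (not isolated)
Conditions: BCl3 (1.5 equiv), CH2Cl2, −78 → −20 °C; then H2O, NaHCO3
Reagents that add atoms: none
Why: Chelation-assisted Lewis acid dealkylation, in which BCl3 bridges the C6 ketone and the C7 ether oxygen and removes the secondary isopropyl group as 2-chloropropane much faster than either methyl ether at low temperature, after which aqueous work-up hydrolyses aryloxyborane 20 to the hydrogen-bonded phenol.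

Compound list
1 | cyclobutane-1,3-dione | O=C1CC(=O)C1 | starting material
2 | 3-isopropoxycyclobut-2-en-1-one | CC(C)OC1=CC(=O)C1 | intermediate
3 | 2-iodo-3-isopropoxycyclobut-2-en-1-one | CC(C)OC1=C(I)C(=O)C1 | intermediate
4 | 4-ethynylanisole | COc1ccc(C#C)cc1 | starting material
5 | 3-isopropoxy-2-[(4-methoxyphenyl)ethynyl]cyclobut-2-en-1-one | CC(C)OC1=C(C#Cc2ccc(OC)cc2)C(=O)C1 | intermediate
6 | 2-chloro-1,1-dimethoxyethane | COC(CCl)OC | starting material
7 | 1-bromo-3-methylbut-2-ene | CC(C)=CCBr | starting material
8 | 1-chloro-2-methoxyethene (mixture of E and Z isomers, both eliminate to 9) | COC=CCl | intermediate (not isolated)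
9 | methoxyethyne | COC#C | intermediate (not isolated)
10 | sodium methoxyacetylide | [Na+].[C-]#COC | intermediate (not isolated)
11 | 1-methoxy-5-methylhex-4-en-1-yne | COC#CCC=C(C)C | intermediate
12 | 3-isopropoxy-2-[(4-methoxyphenyl)ethynyl]buta-1,3-dien-1-one (vinylketene) | C=C(OC(C)C)C(C#Cc1ccc(OC)cc1)=C=O | intermediate (not isolated)
13 | racemic 4-(1-isopropoxyethenyl)-3-methoxy-4-[(4-methoxyphenyl)ethynyl]-2-(3-methylbut-2-enyl)cyclobut-2-en-1-one | COC1=C(CC=C(C)C)C(=O)C1(C#Cc1ccc(OC)cc1)C(=C)OC(C)C | intermediate (not isolated)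
14 | (3E)-5-isopropoxy-3-methoxy-4-[(4-methoxyphenyl)ethynyl]-2-(3-methylbut-2-enyl)hexa-1,3,5-trien-1-one (dienylketene, isopropoxyvinyl group cis to the ketene) | O=C=C(CC=C(C)C)/C(OC)=C(\C(OC(C)C)=C)C#Cc1ccc(OC)cc1 | intermediate (not isolated)
15 | 5-isopropoxy-3-methoxy-4-[(4-methoxyphenyl)ethynyl]-2-(3-methylbut-2-enyl)cyclohexa-2,4-dien-1-one | CC(C)=CCC1=C(OC)C(C#Cc2ccc(OC)cc2)=C(OC(C)C)CC1=O | intermediate (not isolated)
16 | 5-isopropoxy-3-methoxy-4-[(4-methoxyphenyl)ethynyl]-2-(3-methylbut-2-enyl)phenol | COc1ccc(C#Cc2c(OC(C)C)cc(O)c(CC=C(C)C)c2OC)cc1 | intermediate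
17 | (6Z)-3-isopropoxy-5-methoxy-4-[(4-methoxyphenyl)ethynyl]-6-(3-methylbut-2-enylidene)cyclohexa-2,4-dien-1-one (o-quinone methide) | CC(C)=C/C=C1\C(=O)C=C(OC(C)C)C(C#Cc2ccc(OC)cc2)=C1OC | intermediate (not isolated)
18 | 7-isopropoxy-5-methoxy-6-[(4-methoxyphenyl)ethynyl]-2,2-dimethyl-2H-chromene | COc1ccc(C#Cc2c(OC(C)C)cc3OC(C)(C)C=Cc3c2OC)cc1 | intermediate
19 | 1-(7-isopropoxy-5-methoxy-2,2-dimethyl-2H-chromen-6-yl)-2-(4-methoxyphenyl)ethane-1,2-dione | COc1ccc(C(=O)C(=O)c2c(OC(C)C)cc3OC(C)(C)C=Cc3c2OC)cc1 | intermediate
20 | 1-[7-(dichloroboranyloxy)-5-methoxy-2,2-dimethyl-2H-chromen-6-yl]-2-(4-methoxyphenyl)ethane-1,2-dione | COc1ccc(C(=O)C(=O)c2c(OB(Cl)Cl)cc3OC(C)(C)C=Cc3c2OC)cc1 | intermediate (not isolated)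
21 | 1-(7-hydroxy-5-methoxy-2,2-dimethyl-2H-chromen-6-yl)-2-(4-methoxyphenyl)ethane-1,2-dione | COc1ccc(C(=O)C(=O)c2c(O)cc3c(c2OC)C=CC(C)(C)O3)cc1 | target

Total step count: 8. Longest linear sequence: 7 steps (steps 1, 2, 3, 5, 6, 7, 8); the ynol ether branch (step 4) joins at step 5.

Steps most likely to fail

1. Step 5 (key step). The 4π opening of the vinylogous ester may be so slow that the ynol ether oligomerises or the vinylketene dimerises before capture. The dienylketene may also be diverted through closure onto the alkyne, and the product phenol may be acylated by the vinylketene. The fallback sets out from alkyne 4 and comes back at chromene 18. It takes ring B from a phloroglucinol-derived chromanone and distinguishes the three oxygens by hydrogen bonding to the C4 ketone instead.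
   - Purchased 5,7-dihydroxy-2,2-dimethylchroman-4-one F1 is alkylated at the non-chelated 7-OH (2-bromopropane, K2CO3, DMF) to give 5-hydroxy-7-isopropoxy-2,2-dimethylchroman-4-one F2.
   - Iodination ortho to the chelated 5-OH (BnMe3N·ICl2, CaCO3, CH2Cl2–MeOH) should give 5-hydroxy-6-iodo-7-isopropoxy-2,2-dimethylchroman-4-one F3.
   - Methylation (MeI, K2CO3, DMF, 60 °C) gives 6-iodo-7-isopropoxy-5-methoxy-2,2-dimethylchroman-4-one F4.
   - Reduction (NaBH4, MeOH) gives racemic 6-iodo-7-isopropoxy-5-methoxy-2,2-dimethylchroman-4-ol F5.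
   - Dehydration (TsOH cat., toluene, 60 °C) gives 6-iodo-7-isopropoxy-5-methoxy-2,2-dimethyl-2H-chromene F6.
   - Sonogashira coupling of F6 with 4 (PdCl2(PPh3)2, CuI, Et3N, DMF, 60 °C) gives 18.

2. Step 3. The amine base may add to C3 or cleave the strained iodocyclobutenone, and the alkyne may homocouple under copper. The fallback sets out from alkyne 4 (with iodide 3) and comes back at cyclobutenone 5. Alkyne 4 is converted (n-BuLi, THF, −78 °C; then Bu3SnCl) into tributyl[(4-methoxyphenyl)ethynyl]stannane F7. Amine-free Stille coupling of F7 with 3 (Pd2(dba)3, AsPh3, CuI, DMF, rt) then gives 5.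

3. Step 7. The α-oxo gold carbene may be intercepted by a neighbouring alkoxy oxygen or by the electron-rich arene before the second oxygen transfer, or the released pyridine may slow the catalyst so that oxidation stops halfway. The fallback sets out from chromene 18 and comes back at diketone 19, and avoids a carbene altogether. Hydration of the alkyne without oxidant (Ph3PAuNTf2 cat., H2O, dioxane, 80 °C) should give 1-(7-isopropoxy-5-methoxy-2,2-dimethyl-2H-chromen-6-yl)-2-(4-methoxyphenyl)ethan-1-one F8, possibly with its regioisomer 2-(7-isopropoxy-5-methoxy-2,2-dimethyl-2H-chromen-6-yl)-1-(4-methoxyphenyl)ethan-1-one F9. Riley oxidation of the doubly activated methylene (SeO2, dioxane, 90 °C) converts either ketone into 19. The chromene has no allylic C–H, so SeO2 has no second site of attack.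

Further compounds
F1 | step 5 | 5,7-dihydroxy-2,2-dimethylchroman-4-one | CC1(C)CC(=O)c2c(O)cc(O)cc2O1
F2 | step 5 | 5-hydroxy-7-isopropoxy-2,2-dimethylchroman-4-one | CC(C)Oc1cc(O)c2C(=O)CC(C)(C)Oc2c1
F3 | step 5 | 5-hydroxy-6-iodo-7-isopropoxy-2,2-dimethylchroman-4-one | CC(C)Oc1cc2OC(C)(C)CC(=O)c2c(O)c1I
F4 | step 5 | 6-iodo-7-isopropoxy-5-methoxy-2,2-dimethylchroman-4-one | CC(C)Oc1cc2OC(C)(C)CC(=O)c2c(OC)c1I
F5 | step 5 | racemic 6-iodo-7-isopropoxy-5-methoxy-2,2-dimethylchroman-4-ol | CC(C)Oc1cc2OC(C)(C)CC(O)c2c(OC)c1I
F6 | step 5 | 6-iodo-7-isopropoxy-5-methoxy-2,2-dimethyl-2H-chromene | CC(C)Oc1cc2OC(C)(C)C=Cc2c(OC)c1I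
F7 | step 3 | tributyl[(4-methoxyphenyl)ethynyl]stannane | CCCC[Sn](CCCC)(CCCC)C#Cc1ccc(OC)cc1
F8 | step 7 | 1-(7-isopropoxy-5-methoxy-2,2-dimethyl-2H-chromen-6-yl)-2-(4-methoxyphenyl)ethan-1-one | COc1ccc(CC(=O)c2c(OC(C)C)cc3OC(C)(C)C=Cc3c2OC)cc1
F9 | step 7 | 2-(7-isopropoxy-5-methoxy-2,2-dimethyl-2H-chromen-6-yl)-1-(4-methoxyphenyl)ethan-1-one | COc1ccc(C(=O)Cc2c(OC(C)C)cc3OC(C)(C)C=Cc3c2OC)cc1
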